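The quinone ring is disconnected at the bond between carbonyl carbon C4 (the carbonyl flanked by the octadecyl-bearing C3) and the methoxy-bearing C5. The key step exploits the C1/C4 para-dicarbonyl pattern of the six-membered ring with hydrogen at C6: such a ring is the cycloaromatisation product of an enyne-ketene. A squarate-derived 4-hydroxy-4-(methoxyethynyl)cyclobutenone with octadecyl and tert-butoxy on its double bond is heated; the four-membered ring opens to a ketene whose carbon bonds to the ynol ether terminus, and hydrogen transfer from the hydroxyl delivers the fully substituted quinone in one operation. Trifluoroacetic acid then frees the C2 hydroxyl in the same flask.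

Key step: step 4

Remark on the chemistry: ring atoms are numbered as in 2-hydroxy-5-methoxy-3-octadecyl-1,4-benzoquinone. The target has no stereocentre, so the carbinol centre of the cyclobutenone intermediates is made racemic and vanishes in step 4. Compound 2 is taken as its commercial THF solution.

Step 1
Reactants: 1 di-tert-butyl squarate; 2 octadecylmagnesium chloride
Product: 5 3-tert-butoxy-4-octadecylcyclobut-3-ene-1,2-dione, via chloromagnesium alkoxide adduct 3 (not isolated), via adduct trifluoroacetate 4 (not isolated)
Conditions: 2 (1.05 equiv) added to 1, THF, −78 to −40 °C; then (CF3CO)2O, −78 °C; cold aq. NaHCO3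
Reagents that add atoms: none
Why: Grignard 1,2-addition to one carbonyl of the squarate ester, then trifluoroacetylation of the tertiary alkoxide, ionisation assisted by the vinylogous tert-butoxy group and loss of the tert-butyl cation should give the 3-alkyl-4-alkoxycyclobutenedione (the standard squarate ester to cyclobutenedione transposition), with slow addition at low temperature keeping the second carbonyl from reacting.

Step 2
Reactants: 6 2-chloro-1,1-dimethoxyethane
Product: 8 methoxyacetylene, via sodium methoxyacetylide 7 (not isolated)
Conditions: NaNH2 (3 equiv), liquid NH3, −33 °C; NH3 evaporated; cold saturated aq. NaCl, −20 °C; distilled into a −78 °C receiver and kept as a cold THF solution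
Reagents that add atoms: none
Why: Base-induced double elimination of the chloroacetal (loss of methoxide, then of chloride) followed by deprotonation should give the sodium acetylide, which brine protonates to the low-boiling ynol ether; this is the classical preparation of alkoxyacetylenes.

Step 3
Reactants: 8 methoxyacetylene; 5 3-tert-butoxy-4-octadecylcyclobut-3-ene-1,2-dione
Product: 11 3-tert-butoxy-4-hydroxy-4-(methoxyethynyl)-2-octadecylcyclobut-2-en-1-one (racemic), via lithium methoxyacetylide 9 (not isolated), via lithium alkoxide 10 (not isolated)
Conditions: 8 (1.3 equiv), n-BuLi (1.2 equiv), THF, −78 °C; then 5 in THF, −78 °C; saturated aq. NH4Cl, −78 °C to rt; fast chromatography on Et3N-deactivated silica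
Reagents that add atoms: none
Why: Acetylide 1,2-addition to a 3-alkoxycyclobutenedione should occur at the ketone-like carbonyl next to the tert-butoxy-bearing carbon, because the other carbonyl is deactivated as a vinylogous ester; the new carbinol centre is racemic and is erased in step 4.

Step 4
Reactants: 11 3-tert-butoxy-4-hydroxy-4-(methoxyethynyl)-2-octadecylcyclobut-2-en-1-one
Product: 15 irisoquin (2-hydroxy-5-methoxy-3-octadecylcyclohexa-2,5-diene-1,4-dione), via enyne-ketene 12 (not isolated), via diradical 13 (not isolated), via tert-butoxyquinone 14 (not isolated)
Conditions: degassed toluene (0.01 M), 110 °C; then evaporation, CF3CO2H/CH2Cl2 (1:4), 0 °C to rt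
Reagents that add atoms: none
Why: Heating should induce conrotatory 4π-electrocyclic opening of the cyclobutenone, in which the donor hydroxyl rotates outward (torquoselectivity) so that the methoxyethynyl group lies cis to the ketene in 12. The ketene carbon, whose other neighbour is the octadecyl-bearing carbon, then bonds to the methoxy-bearing alkyne terminus in a 6-endo-dig cycloaromatisation to the aryl σ,phenoxyl diradical 13, and transfer of the hydroxyl hydrogen to the σ-radical carbon gives quinone 14 with that hydrogen at C6. The closest known reaction type is the Moore rearrangement of 4-alkynyl-4-hydroxycyclobutenones to 1,4-benzoquinones, a relative of the Myers–Saito enyne-allene cyclisation. No stereocentre is formed and the racemic carbinol centre of 11 is destroyed. The step needs six- over five-membered ring closure, which the alkoxy substituent should secure because it offers no stabilisation to the exocyclic vinyl radical that the five-membered closure would create; the placement of all four substituents is fixed by the position of the carbonyl in 11. Trifluoroacetic acid then cleaves the tert-butyl vinylogous ester by loss of isobutene without touching the methyl ether, giving 15.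

Compound list
1 | di-tert-butyl squarate (3,4-di-tert-butoxycyclobut-3-ene-1,2-dione) | CC(C)(C)OC1=C(OC(C)(C)C)C(=O)C1=O | starting material
2 | octadecylmagnesium chloride | CCCCCCCCCCCCCCCCCC[Mg]Cl | starting material
3 | chloromagnesium 2,3-di-tert-butoxy-1-octadecyl-4-oxocyclobut-2-en-1-olate (racemic) | CCCCCCCCCCCCCCCCCCC1(O[Mg]Cl)C(OC(C)(C)C)=C(OC(C)(C)C)C1=O | intermediate
4 | 2,3-di-tert-butoxy-1-octadecyl-4-oxocyclobut-2-en-1-yl trifluoroacetate (racemic) | CCCCCCCCCCCCCCCCCCC1(OC(=O)C(F)(F)F)C(OC(C)(C)C)=C(OC(C)(C)C)C1=O | intermediate
5 | 3-tert-butoxy-4-octadecylcyclobut-3-ene-1,2-dione | CCCCCCCCCCCCCCCCCCC1=C(OC(C)(C)C)C(=O)C1=O | intermediate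
6 | 2-chloro-1,1-dimethoxyethane | COC(CCl)OC | starting material
7 | sodium methoxyacetylide | [Na+].[C-]#COC | intermediate
8 | methoxyacetylene (methoxyethyne) | COC#C | intermediate
9 | lithium methoxyacetylide | [Li]C#COC | intermediate
10 | lithium 2-tert-butoxy-1-(methoxyethynyl)-3-octadecyl-4-oxocyclobut-2-en-1-olate (racemic) | CCCCCCCCCCCCCCCCCCC1=C(OC(C)(C)C)C(O[Li])(C#COC)C1=O | intermediate
11 | 3-tert-butoxy-4-hydroxy-4-(methoxyethynyl)-2-octadecylcyclobut-2-en-1-one (racemic) | CCCCCCCCCCCCCCCCCCC1=C(OC(C)(C)C)C(O)(C#COC)C1=O | intermediate
12 | (3Z)-3-tert-butoxy-4-hydroxy-6-methoxy-2-octadecylhexa-1,3-dien-5-yn-1-one (enyne-ketene) | CCCCCCCCCCCCCCCCCCC(=C=O)/C(OC(C)(C)C)=C(/O)C#COC | intermediate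
13 | 3-tert-butoxy-4-hydroxy-6-methoxy-2-octadecylphenoxyl with a σ-radical at C5 (diradical) | CCCCCCCCCCCCCCCCCCc1c([O])c(OC)[c]c(O)c1OC(C)(C)C | intermediate
14 | 2-tert-butoxy-5-methoxy-3-octadecylcyclohexa-2,5-diene-1,4-dione | CCCCCCCCCCCCCCCCCCC1=C(OC(C)(C)C)C(=O)C=C(OC)C1=O | intermediate
15 | irisoquin (2-hydroxy-5-methoxy-3-octadecylcyclohexa-2,5-diene-1,4-dione) | CCCCCCCCCCCCCCCCCCC1=C(O)C(=O)C=C(OC)C1=O | target

Total step count: 4
Longest linear sequence: 3 steps (steps 1, 3 and 4 from di-tert-butyl squarate); step 2 is a one-step branch that joins at step 3.

Steps most likely to fail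

Step 4. The enyne-ketene may partition toward five-membered ring closure (bonding of the ketene carbon to the proximal alkyne carbon, leading to an alkylidenecyclopentenedione), or the ynol ether may rearrange under heat or trace acid before the ring opens. The fallback sets out from 11 and comes back at 14. Semi-hydrogenation of the ynol ether (H2, Pd on CaCO3 poisoned with Pb(OAc)2, quinoline, EtOAc, rt) should give the (Z)-2-methoxyvinyl carbinol F1. Thermolysis of F1 in toluene at 110 °C is then a closed-shell sequence of four-electron ring opening, six-electron electrocyclisation and enolisation; it can only form the six-membered ring, forms the same ring bond, and should give hydroquinone F2. Oxidation of F2 with Ag2O in Et2O should give tert-butoxyquinone 14, which is taken through the CF3CO2H stage of step 4.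

Step 3. The alkoxyethynyl carbinol may undergo acid-promoted rearrangement to an unsaturated ester, or hydration of the ynol ether, during aqueous work-up and chromatography. The fallback sets out from lithium alkoxide 10 and comes back at 15. The alkoxide is trapped in the flask with Me3SiCl at −78 °C and worked up without water (pentane, filtration), so that the free carbinol is never formed; this should give silyl ether F3. Thermolysis of F3 in toluene follows the same ring opening and ring closure, but silicon instead of hydrogen migrates to the σ-radical carbon, which should give the 6-silylquinone F4. CF3CO2H in CH2Cl2 should then both remove the tert-butyl group and ipso-protodesilylate the electron-rich carbon next to the methoxy-bearing carbon, giving 15.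

Step 2. The very volatile alkyne may be lost on isolation, and co-distilled ammonia or water would later consume n-BuLi or attack 5. The fallback avoids the free alkyne; it sets out from commercial trichloroethylene in place of 6 (this branch has no earlier numbered compound) and comes back at 9. Net vinylic substitution of trichloroethylene by NaOMe in THF should give (E)-1,2-dichloro-1-methoxyethene F5. Treatment of F5 with n-BuLi (2 equiv, THF, −78 to −40 °C) should give lithium methoxyacetylide 9 by dehydrochlorination and chlorine–lithium exchange, and 9 is used directly in step 3.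

Further compounds
F1 | step 4 | 3-tert-butoxy-4-hydroxy-4-[(Z)-2-methoxyethenyl]-2-octadecylcyclobut-2-en-1-one (racemic) | CCCCCCCCCCCCCCCCCCC1=C(OC(C)(C)C)C(O)(/C=C\OC)C1=O
F2 | step 4 | 2-tert-butoxy-5-methoxy-3-octadecylbenzene-1,4-diol | CCCCCCCCCCCCCCCCCCc1c(O)c(OC)cc(O)c1OC(C)(C)C
F3 | step 3 | 3-tert-butoxy-4-(methoxyethynyl)-2-octadecyl-4-(trimethylsilyloxy)cyclobut-2-en-1-one (racemic) | CCCCCCCCCCCCCCCCCCC1=C(OC(C)(C)C)C(O[Si](C)(C)C)(C#COC)C1=O
F4 | step 3 | 2-tert-butoxy-5-methoxy-3-octadecyl-6-(trimethylsilyl)cyclohexa-2,5-diene-1,4-dione | CCCCCCCCCCCCCCCCCCC1=C(OC(C)(C)C)C(=O)C([Si](C)(C)C)=C(OC)C1=O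
F5 | step 2 | (E)-1,2-dichloro-1-methoxyethene | CO/C(Cl)=C\Cl
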